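## Structural features

The target is a trans-fused decalin of the eremophilane type (rings A and B share C5–C10) with seven stereocentres, C2, C4, C5, C7, C8, C9 and C10; all but C2 are contiguous. Ring A carries an axial 2α-hydroxyl and an equatorial 4β-methyl that is cis to the angular 5β-methyl on the quaternary carbon C5; H-10 is α and axial. Ring B carries on three adjacent carbons an axial 7β-isopropenyl group (syn-axial to the C5 methyl), an axial 8α-hydroxyl trans-diaxial to it, and an equatorial 9α-oxygen esterified with (2Z)-3-methylpent-2-enoic acid. O8 and O9 therefore form a cis-diol of which only the equatorial member is acylated. Fragile elements are the Z-configured β,β-disubstituted enoate (geometrical isomerisation through its γ-hydrogens, acyl migration to the cis 8-hydroxyl under base), the acid-sensitive 1,1-disubstituted alkene and the axial alcohols. The real difficulty is stereochemical: the vicinal C4/C5 pair with its quaternary centre, the trans ring fusion, and above all the axial isopropenyl group on C7, which is the less stable orientation and has to be set kinetically. The key step exploits ring A: the axial hydroxyl on C2 stands 1,3 to the methyl-bearing C4, which is the pattern of a 3-methylenecyclohexanol formed when a C2 aldehyde, tethered through C1 to C10, attacks a 2-propenyl group (C3=C4–C15) on C5.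

## Logic of the disconnections

**23 ⇒ 22 ⇒ 18 + 21.** The O2–Si bond and then the C9 O–acyl bond are cut. The enoate is the most fragile group and is therefore introduced last but one; this separates the six-carbon acyl unit from a silyl-protected triol. The forward acylation must choose the equatorial O9 over the axial O8 and keep the Z geometry, and the final desilylation must be non-basic to avoid acyl migration.

**21 ⇒ 20 ⇒ 19.** The C3–CH3 bond of the enoate is cut. An olefination could not tell methyl from ethyl, whereas syn addition of a methyl cuprate to an alkynoate fixes the geometry mechanically. The forward step needs a cold quench so that the alkenyl copper intermediate does not equilibrate.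

**18 ⇒ 16 + 17.** The C7–C11 bond is cut. The trans-diaxial pair C7–C/C8–O is the signature of an epoxide opening; three carbons and two stereocentres are removed and replaced by one epoxide. The forward step demands axial attack at C7, syn to the C5 methyl.

**16 ⇒ 15.** The C7–O and C8–O bonds of the epoxide are cut to the C7=C8 alkene. The 9α-hydroxyl and the axial C5 methyl both direct a peracid to the α face, so the demand is modest. A peracid is preferred to a vanadium catalyst, which tends to oxidise pseudo-equatorial cyclohexenols to enones.

**15 ⇒ 14 ⇒ 13 ⇒ 12 ⇒ 11.** The C7=C8 alkene is traced back to the axial C8 hydroxyl of a cis-8α,9α-diol, and the diol (C8–O, C9–O cut) to the C8=C9 alkene. The shorter path, base-induced isomerisation of an 8α,9α-epoxide, is not used. In the rigid trans-decalin the only hydrogen that is syn and pseudo-axial to such an epoxide is H-10, so the wrong allylic alcohol would be expected. Dehydration of the axial C8 hydroxyl can only go toward C7. The price is a temporary silyl group on O9, whose introduction must discriminate equatorial from axial hydroxyl.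

**11 ⇒ 10 ⇒ 9.** The O–Si bond and the C4–H/C15–H bonds are cut, returning the 4-methylidene group. This turns the C4 stereocentre into an alkene that the key step produces. The forward hydrogenation must give the equatorial methyl and must spare C8=C9.

**9 ⇒ 8 (key).** The C2–C3 bond is cut, opening ring A to an aldehyde and an isopropenyl group on the pre-set trans C5/C10 pair. One ring, one bond and the C2 stereocentre are removed. The forward step must run through the chair transition state with axial oxygen. Compared centre by centre with 23, compounds 8 and 9 carry the required configuration at C5, C10 and (for 9) C2.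

**8 ⇒ 7 ⇒ 5 + 6.** The C10–C1 bond is cut by a Claisen retron. The C10 stereocentre next to the quaternary carbon is thereby derived from a carbinol centre at C8 by suprafacial transfer; this is the only reliable way to distinguish the methyl and isopropenyl faces of C5. The demand is a defined C8 configuration.

**5 ⇒ 4 ⇒ 3 ⇒ 1 + 2.** The C8–H bond is cut (ketone), then C9=C10 (aldol) and C5–C6 (Michael). The ring is reduced to two four- and six-carbon commercial components. The forward annulation must create the quaternary centre enantioselectively, which is the weakest point before the key step.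

## Other disconnections considered

**Alternative 1:** The cut runs through C5–C10 and C6–C7 and opens both rings to the acyclic (E,E)-triene A2. In A2 a 2-alkylacrolein (C5=C6, formyl on C5) is tethered through C4–C1 to the diene C7=C8–C9=C10. In the forward direction A2 would cyclise, thermally or with Et2AlCl, to the trans-octalin A1. The formyl group would later become the C5 methyl, the dioxolane the C2 alcohol and the protected hydroxypropyl arm the isopropenyl group.

- In its favour: two rings, the quaternary carbon and the C5/C10/C7 relationships arise in one pericyclic step from alkene geometry. A1 also already carries the C7 substituent next to C8=C9, so α-face dihydroxylation would give the 8α,9α-diol directly. On this point it is better than the chosen plan, which has to move the alkene and rebuild the C8 oxygen (steps 8 to 12).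
- Against it here: the trans fusion and the axial C7 arm must come from one of several competing transition states of a dienophile activated at its internal carbon. The C4 methyl is the only resident control, and the C7 arm is forced syn-axial to the formyl group. A2 itself needs a stereodefined diene, two stereocentres and three protecting groups. After A1, a neopentyl formyl group must be reduced to methyl, the ketal reduced to the axial alcohol and the side chain dehydrated.
- Comparison: in bond-forming power the alternative is superior (two rings and two bonds against one of each). Mechanistically both are concerted and read from a chair-like transition state, but the ene step has a single low-energy geometry. In step count the alternative is expected to be longer.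

**Alternative 2:** The cut runs through C3–C4 and C5–C10 of ring A and gives (E)-2-methylbut-2-enal A5 and the 2-silyloxydiene A4. In the forward direction A5, bound to a chiral oxazaborolidinium Lewis acid, would add to A4 to give the ring A cyclohexene A3 with a silyl enol ether at C1=C2.

- In its favour: the cis C4/C5 methyl pair follows directly from the E geometry of A5, and the quaternary centre is made in a catalytic enantioselective step of a well-studied class. In absolute stereocontrol this plan is the better one, since the chosen route relies on an amine-catalysed annulation in which the two groups on the enamine carbon are of similar size.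
- Against it here: to match the target, the benzyloxymethyl group on C10 must end trans to the formyl group. The cycloaddition therefore has to run with the formyl group exo, which α-methyl enals often do but not dependably. A5 is a β-substituted, sluggish dienophile. C7 and C8 are absent from A3, so ring B and its three stereocentres must be built afterwards from a neopentyl aldehyde.
- Comparison: structurally A3 solves C4/C5 but leaves C2 as a masked ketone, whereas the ene step sets C2 itself. Mechanistically both are Lewis-acid-promoted pericyclic reactions of equal standing. In step count the ring B annulation makes the alternative longer.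

**Alternative 3:** The cut removes C8: the C7–C8 and C8–C9 bonds are disconnected and ring B contracts to the cyclopentanone of hydrindanone A7 (drawn cis-fused). In the forward direction (trimethylsilyl)diazomethane A8 with Sc(OTf)3 would add to the C9 carbonyl, C7 would migrate to insert C8, and K2CO3 in methanol would remove silicon and equilibrate C10 to give decalone A6.

- In its favour: angular-methyl hydrindanones are classical building blocks available in high enantiomeric purity, so absolute configuration rests on firm ground. Here the alternative is at least the equal of the chosen plan. The product also has oxygen on C9 from the start.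
- Against it here: the trans fusion depends on an equilibration whose preference is small when C5 carries an angular methyl. The C9 ketone must later be reduced to the equatorial 9α-alcohol by hydride delivery past the syn-axial C5 methyl, the disfavoured direction. Migration of C10 instead of C7 would give the regioisomer. C7 and C8 still have to be functionalised from the ketone.
- Comparison: structurally the step adds one carbon and no stereocentre, against one ring and one stereocentre. Mechanistically a 1,2-shift with two candidate migrating groups is less predictable than the geometrically constrained ene reaction. In step count the plans are similar up to the bicycle and the alternative is longer afterwards.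

Key step: step 5

Remark (numbering): the decalin is numbered as in eremophilanes (ring A = C1–C5, C10; ring B = C5–C10; C14 on C5, C15 on C4, C11–C13 on C7); β is the face of the C5 methyl, α the face of H-10.

Remark (reagents): (2Z)-3-methylpent-2-enoic acid is not assumed to be a catalogue compound and is made in steps 13 and 14; the facial sense of the catalysts in steps 1 and 2 is assigned by the usual steric models, and both enantiomers of each are commercial.

## Steps

Step 1
Reactants: 1 2,3-dimethylbut-2-enal; 2 but-3-en-2-one
Product: 4 (S)-4-methyl-4-(prop-1-en-2-yl)cyclohex-2-en-1-one, via keto aldehyde 3 (not isolated)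
Conditions: (R)-2-[diphenyl(trimethylsilyloxy)methyl]pyrrolidine (20 mol%), PhCO2H (20 mol%), CHCl3, 0 °C → rt; then KOH (cat.), MeOH, rt
Reagents that add atoms: none
Why: Amine-catalysed Robinson annulation: the amine converts 1 into a dienamine whose α-carbon adds to 2 in a Michael reaction, creating the quaternary carbon (future C5) on the face left open by the diaryl(silyloxy)methyl group with the isopropenyl arm expected anti to nitrogen; hydrolysis gives 3 and base-induced aldol condensation of its methyl ketone onto the aldehyde closes the enone; the (R)-catalyst is chosen by the steric-shielding model and its enantiomer would be used if the sense proved opposite.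

Step 2
Reactants: 4 (S)-4-methyl-4-(prop-1-en-2-yl)cyclohex-2-en-1-one
Product: 5 (1S,4S)-4-methyl-4-(prop-1-en-2-yl)cyclohex-2-en-1-ol
Conditions: (R)-Me-CBS oxazaborolidine (20 mol%), catecholborane, toluene, −78 °C; aq. NaOH work-up
Reagents that add atoms: none
Why: Corey–Bakshi–Shibata 1,2-reduction under reagent control: with the alkenyl arm as the large group the (R)-oxazaborolidine should give the (S)-carbinol (OH cis to the C5 methyl), the remote quaternary centre exerting little bias; catecholborane does not hydroborate the isopropenyl group at −78 °C, and any minor enantiomer of 4 is converted into a diastereomer that can be removed.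

Step 3
Reactants: 5 (1S,4S)-4-methyl-4-(prop-1-en-2-yl)cyclohex-2-en-1-ol; 6 triethyl orthoacetate
Product: 7 ethyl 2-[(1S,6S)-6-methyl-6-(prop-1-en-2-yl)cyclohex-2-en-1-yl]acetate
Conditions: 6 (5 equiv), EtCO2H (5 mol%), 140 °C, EtOH distilled off
Reagents that add atoms: none
Why: Johnson–Claisen rearrangement: the ketene acetal formed by exchange rearranges suprafacially, so the β C8–O bond is traded for a β C10–C1 bond, placing the acetate arm cis to the C5 methyl and trans to the isopropenyl group and moving the alkene to C8=C9.

Step 4
Reactants: 7 ethyl 2-[(1S,6S)-6-methyl-6-(prop-1-en-2-yl)cyclohex-2-en-1-yl]acetate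
Product: 8 2-[(1S,6S)-6-methyl-6-(prop-1-en-2-yl)cyclohex-2-en-1-yl]acetaldehyde
Conditions: i-Bu2AlH (1.1 equiv), CH2Cl2, −78 °C; aq. potassium sodium tartrate
Reagents that add atoms: none
Why: Partial reduction of an ester by i-Bu2AlH, which stops at the aluminium hemiacetal at −78 °C and releases the aldehyde on work-up; no stereocentre is touched.

Step 5
Reactants: 8 2-[(1S,6S)-6-methyl-6-(prop-1-en-2-yl)cyclohex-2-en-1-yl]acetaldehyde
Product: 9 (2R,4aS,8aS)-4a-methyl-4-methylidene-1,2,3,4,4a,5,6,8a-octahydronaphthalen-2-ol (5β-methyl-4-methylidene-trans-Δ8-octalin-2α-ol)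
Conditions: Me2AlCl (1.5 equiv), CH2Cl2, −78 → 0 °C
Reagents that add atoms: none
Why: Me2AlCl binds the aldehyde oxygen and the activated carbon C2 is attacked by the terminal carbon C3 of the 1,1-disubstituted alkene while a hydrogen of the C15 methyl passes to oxygen in a concerted, asynchronous six-centre process (intramolecular type-two carbonyl-ene reaction), the closest known reaction type being the Me2AlCl-promoted cyclisation of 5-methylhex-5-enals to axial 3-methylenecyclohexanols. Ring A closes as a six-membered ring in which both ene carbons C3 and C4 become ring members (endo with respect to the alkene, exo with respect to the carbonyl), C2–C3 being the only skeletal bond formed. The one new stereocentre, C2, is controlled by the bicyclic transition state: the forming ring is a chair held by the pre-set trans C5/C10 pair (both arms equatorial on ring B), and the carbonyl oxygen must be axial to reach the C15 hydrogen across C2–C3–C4, which puts it on the α face, syn to H-10. An equatorial oxygen would need a boat. Chemoselectivity is needed against the ring alkene C8=C9, which cannot reach the aldehyde without forming a four-membered or strained bridged ring, and against stepwise ionisation to a C4 cation with methyl migration from C5; the concerted path and low temperature should secure this. Me2AlCl is chosen over stronger Lewis acids because the alcohol–aluminium complex loses methane and so removes the proton that would otherwise start Prins-type reactions or isomerise the exocyclic alkene. More than one equivalent is used because the product alkoxide retains the aluminium.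

Step 6
Reactants: 9 5β-methyl-4-methylidene-trans-Δ8-octalin-2α-ol
Product: 10 4β,5β-dimethyl-trans-Δ8-octalin-2α-ol
Conditions: Mn(dpm)3 (10 mol%), PhSiH3, t-BuOOH, i-PrOH, rt
Reagents that add atoms: none
Why: Hydrogen-atom-transfer hydrogenation (Mukaiyama type): the manganese hydride adds a hydrogen atom to C15 to give the tertiary C4 radical, which is quenched by axial hydrogen delivery on the α face, leaving the methyl equatorial (4β, cis to the C5 methyl) and avoiding the 1,3-diaxial clash with O2 of the 4α epimer; the 1,2-disubstituted C8=C9 alkene would give only a secondary radical and reacts much more slowly.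

Step 7
Reactants: 10 4β,5β-dimethyl-trans-Δ8-octalin-2α-ol
Product: 11 2α-(tert-butyldimethylsilyloxy)-4β,5β-dimethyl-trans-Δ8-octalin
Conditions: TBSOTf, 2,6-lutidine, CH2Cl2, 0 °C
Reagents that add atoms: tert-butyldimethylsilyl trifluoromethanesulfonate, CC(C)(C)[Si](C)(C)OS(=O)(=O)C(F)(F)F
Why: Silyl triflate silylation of the hindered axial alcohol; the ether has to survive steps 8 to 15 and be removable by acidic fluoride at the end.

Step 8
Reactants: 11 2α-(tert-butyldimethylsilyloxy)-4β,5β-dimethyl-trans-Δ8-octalin
Product: 12 2α-(tert-butyldimethylsilyloxy)-4β,5β-dimethyl-trans-decalin-8α,9α-diol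
Conditions: OsO4 (2 mol%), NMO, acetone–H2O, rt
Reagents that add atoms: osmium tetroxide, O=[Os](=O)(=O)=O; N-methylmorpholine N-oxide (terminal oxygen source), C[N+]1([O-])CCOCC1
Why: Catalytic osmium tetroxide cis-dihydroxylation: the reagent adds to the α face of C8=C9 because the β face is screened by the axial C5 methyl (1,3 to C9), giving the 8α,9α-diol with the C9 oxygen in its final configuration.

Step 9
Reactants: 12 2α-(tert-butyldimethylsilyloxy)-4β,5β-dimethyl-trans-decalin-8α,9α-diol
Product: 13 2α-(tert-butyldimethylsilyloxy)-9α-(triethylsilyloxy)-4β,5β-dimethyl-trans-decalin-8α-ol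
Conditions: Et3SiCl (1.05 equiv), imidazole, DMF, −20 °C
Reagents that add atoms: chlorotriethylsilane, CC[Si](CC)(CC)Cl
Why: Kinetic monosilylation of a cis-1,2-diol: the equatorial 9α-hydroxyl is less hindered than the axial 8α-hydroxyl with its two syn-axial hydrogens and should be silylated first by one equivalent of chlorosilane at low temperature.

Step 10
Reactants: 13 2α-(tert-butyldimethylsilyloxy)-9α-(triethylsilyloxy)-4β,5β-dimethyl-trans-decalin-8α-ol
Product: 15 2α-(tert-butyldimethylsilyloxy)-4β,5β-dimethyl-trans-Δ7-octalin-9α-ol, via allylic triethylsilyl ether 14 (not isolated)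
Conditions: Burgess reagent (methyl N-(triethylammoniosulfonyl)carbamate), toluene, 60 °C; then PPTS, MeOH, rt
Reagents that add atoms: none
Why: Burgess dehydration (syn elimination through the sulfamate ester) followed by acidic methanolysis of the triethylsilyl ether: the axial C8 sulfamate has a cis hydrogen only on C7, because C9 carries oxygen on that face, so the alkene can only form as C7=C8 and H-10 is never involved; PPTS in methanol then frees the allylic 9α-hydroxyl without touching the secondary tert-butyldimethylsilyl ether.

Step 11
Reactants: 15 2α-(tert-butyldimethylsilyloxy)-4β,5β-dimethyl-trans-Δ7-octalin-9α-ol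
Product: 16 7α,8α-epoxy-2α-(tert-butyldimethylsilyloxy)-4β,5β-dimethyl-trans-decalin-9α-ol
Conditions: m-CPBA, NaHCO3, CH2Cl2, 0 °C
Reagents that add atoms: 3-chloroperoxybenzoic acid, OOC(=O)c1cccc(Cl)c1
Why: Hydroxyl-directed peracid epoxidation of a cyclohexenol with a pseudo-equatorial hydroxyl: hydrogen bonding delivers oxygen cis to the 9α-OH and the axial C5 methyl blocks the β face at C7, so both effects give the 7α,8α-epoxide.

Step 12
Reactants: 16 7α,8α-epoxy-2α-(tert-butyldimethylsilyloxy)-4β,5β-dimethyl-trans-decalin-9α-ol; 17 isopropenylmagnesium bromide
Product: 18 2α-(tert-butyldimethylsilyloxy)-4β,5β-dimethyl-7β-(prop-1-en-2-yl)-trans-decalin-8α,9α-diol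
Conditions: 17 (4 equiv), CuI (20 mol%), THF, −30 → 0 °C; aq. NH4Cl
Reagents that add atoms: none
Why: Copper-catalysed Grignard opening of an epoxide under the Fürst–Plattner rule: in the rigid trans-decalin only attack at C7 from the β face leads to a chair with diaxial carbon and oxygen, so the isopropenyl group enters axially at C7 with inversion and the 8α-hydroxyl is regenerated, as in diaxial openings of 2α,3α-epoxy-5α-steroids; the first equivalent of 17 deprotonates the 9-hydroxyl.

Step 13
Reactants: 19 ethyl pent-2-ynoate
Product: 20 ethyl (2Z)-3-methylpent-2-enoate
Conditions: Me2CuLi (from MeLi and CuI), THF, −78 °C; MeOH then aq. NH4Cl at −78 °C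
Reagents that add atoms: lithium dimethylcuprate (from methyllithium and CuI), [Li+].C[Cu-]C
Why: Syn carbocupration (conjugate addition of a lithium dialkylcuprate to an alk-2-ynoate): methyl and copper add cis across the triple bond and cold protonation replaces copper with retention, so methyl ends trans and ethyl cis to the ester, which is the Z-enoate.

Step 14
Reactants: 20 ethyl (2Z)-3-methylpent-2-enoate
Product: 21 (2Z)-3-methylpent-2-enoic acid
Conditions: LiOH, THF–H2O, rt; then aq. HCl
Reagents that add atoms: lithium hydroxide, [Li+].[OH-]
Why: Saponification by hydroxide attack at the ester carbonyl; the alkene geometry is not affected under these mild conditions.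

Step 15
Reactants: 18 2α-(tert-butyldimethylsilyloxy)-4β,5β-dimethyl-7β-(prop-1-en-2-yl)-trans-decalin-8α,9α-diol; 21 (2Z)-3-methylpent-2-enoic acid
Product: 22 2α-(tert-butyldimethylsilyloxy)-8α-hydroxy-4β,5β-dimethyl-7β-(prop-1-en-2-yl)-trans-decalin-9α-yl (2Z)-3-methylpent-2-enoate
Conditions: DCC, DMAP (10 mol%), CH2Cl2, 0 °C → rt
Reagents that add atoms: none
Why: Steglich esterification: the activated acid should react with the equatorial 9α-hydroxyl of the cis-diol in preference to the axial 8α-hydroxyl, and the absence of a stoichiometric amine base at low temperature limits γ-deprotonation of the activated acid and hence loss of the Z geometry.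

Step 16
Reactants: 22 2α-(tert-butyldimethylsilyloxy)-8α-hydroxy-4β,5β-dimethyl-7β-(prop-1-en-2-yl)-trans-decalin-9α-yl (2Z)-3-methylpent-2-enoate
Product: 23 2α,8α-dihydroxy-4β,5β-dimethyl-7β-(prop-1-en-2-yl)-trans-decalin-9α-yl (2Z)-3-methylpent-2-enoate (CNP0129603.1)
Conditions: HF·pyridine, pyridine–THF, 0 °C → rt
Reagents that add atoms: none
Why: Fluoride cleavage of the silyl ether under buffered acidic conditions, which avoid base-induced acyl migration from O9 to the cis O8 and leave the enoate and the isopropenyl group intact.

## Compound list

1 | 2,3-dimethylbut-2-enal | CC(C)=C(C)C=O | starting material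
2 | but-3-en-2-one | CC(=O)C=C | starting material
3 | (R)-2-methyl-5-oxo-2-(prop-1-en-2-yl)hexanal | C=C(C)[C@@](C=O)(C)CCC(C)=O | intermediate
4 | (S)-4-methyl-4-(prop-1-en-2-yl)cyclohex-2-en-1-one | C=C(C)[C@@]1(C)CCC(=O)C=C1 | intermediate
5 | (1S,4S)-4-methyl-4-(prop-1-en-2-yl)cyclohex-2-en-1-ol | C=C(C)[C@@]1(C)CC[C@H](O)C=C1 | intermediate
6 | triethyl orthoacetate | CCOC(C)(OCC)OCC | starting material
7 | ethyl 2-[(1S,6S)-6-methyl-6-(prop-1-en-2-yl)cyclohex-2-en-1-yl]acetate | C=C(C)[C@@]1(C)CCC=C[C@@H]1CC(=O)OCC | intermediate
8 | 2-[(1S,6S)-6-methyl-6-(prop-1-en-2-yl)cyclohex-2-en-1-yl]acetaldehyde | C=C(C)[C@@]1(C)CCC=C[C@@H]1CC=O | intermediate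
9 | (2R,4aS,8aS)-4a-methyl-4-methylidene-1,2,3,4,4a,5,6,8a-octahydronaphthalen-2-ol | C1C[C@]2(C)C(=C)C[C@H](O)C[C@H]2C=C1 | intermediate
10 | 4β,5β-dimethyl-trans-Δ8-octalin-2α-ol | C1C[C@]2(C)[C@@H](C)C[C@H](O)C[C@H]2C=C1 | intermediate
11 | 2α-(tert-butyldimethylsilyloxy)-4β,5β-dimethyl-trans-Δ8-octalin | C1C[C@]2(C)[C@@H](C)C[C@H](O[Si](C)(C)C(C)(C)C)C[C@H]2C=C1 | intermediate
12 | 2α-(tert-butyldimethylsilyloxy)-4β,5β-dimethyl-trans-decalin-8α,9α-diol | C1C[C@]2(C)[C@@H](C)C[C@H](O[Si](C)(C)C(C)(C)C)C[C@H]2[C@H](O)[C@@H]1O | intermediate
13 | 2α-(tert-butyldimethylsilyloxy)-9α-(triethylsilyloxy)-4β,5β-dimethyl-trans-decalin-8α-ol | C1C[C@]2(C)[C@@H](C)C[C@H](O[Si](C)(C)C(C)(C)C)C[C@H]2[C@H](O[Si](CC)(CC)CC)[C@@H]1O | intermediate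
14 | 2α-(tert-butyldimethylsilyloxy)-9α-(triethylsilyloxy)-4β,5β-dimethyl-trans-Δ7-octalin | C1=CC[C@]2(C)[C@@H](C)C[C@H](O[Si](C)(C)C(C)(C)C)C[C@H]2[C@@H]1O[Si](CC)(CC)CC | intermediate
15 | 2α-(tert-butyldimethylsilyloxy)-4β,5β-dimethyl-trans-Δ7-octalin-9α-ol | C1=CC[C@]2(C)[C@@H](C)C[C@H](O[Si](C)(C)C(C)(C)C)C[C@H]2[C@@H]1O | intermediate
16 | 7α,8α-epoxy-2α-(tert-butyldimethylsilyloxy)-4β,5β-dimethyl-trans-decalin-9α-ol | [C@@H]13C[C@]2(C)[C@@H](C)C[C@H](O[Si](C)(C)C(C)(C)C)C[C@H]2[C@H](O)[C@@H]1O3 | intermediate
17 | isopropenylmagnesium bromide | C=C(C)[Mg]Br | starting material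
18 | 2α-(tert-butyldimethylsilyloxy)-4β,5β-dimethyl-7β-(prop-1-en-2-yl)-trans-decalin-8α,9α-diol | C=C(C)[C@H]1C[C@]2(C)[C@@H](C)C[C@H](O[Si](C)(C)C(C)(C)C)C[C@H]2[C@H](O)[C@@H]1O | intermediate
19 | ethyl pent-2-ynoate | CCC#CC(=O)OCC | starting material
20 | ethyl (2Z)-3-methylpent-2-enoate | CCOC(=O)/C=C(/C)CC | intermediate
21 | (2Z)-3-methylpent-2-enoic acid | OC(=O)/C=C(/C)CC | intermediate
22 | 2α-(tert-butyldimethylsilyloxy)-8α-hydroxy-4β,5β-dimethyl-7β-(prop-1-en-2-yl)-trans-decalin-9α-yl (2Z)-3-methylpent-2-enoate | C=C(C)[C@H]1C[C@]2(C)[C@@H](C)C[C@H](O[Si](C)(C)C(C)(C)C)C[C@H]2[C@H](OC(=O)/C=C(/C)CC)[C@@H]1O | intermediate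
23 | 2α,8α-dihydroxy-4β,5β-dimethyl-7β-(prop-1-en-2-yl)-trans-decalin-9α-yl (2Z)-3-methylpent-2-enoate (CNP0129603.1) | C=C(C)[C@H]1C[C@]2(C)[C@@H](C)C[C@H](O)C[C@H]2[C@H](OC(=O)/C=C(/C)CC)[C@@H]1O | target

## Step count and least certain steps

Total: 16 steps. Longest linear sequence: 14 steps (steps 1 to 12, 15 and 16); steps 13 and 14 are a two-step side branch that joins at step 15.

**Step 5 (key step).** Most likely failure: stepwise ionisation at C4 instead of the concerted ene path, followed by methyl migration from the adjacent quaternary C5 or chloride capture, or methyl transfer from aluminium to the aldehyde. The cause is that the developing C4 cation is tertiary and flanked by a fully substituted carbon. Fallback, forming the same C2–C3 bond by an organometallic rather than a cationic path: ester 7 would be chlorinated at the isopropenyl methyl by ene-type chlorination (Ca(OCl)2, solid CO2, CH2Cl2–H2O, 0 °C) to give ethyl 2-[(1S,6S)-6-(3-chloroprop-1-en-2-yl)-6-methylcyclohex-2-en-1-yl]acetate F1. Reduction with i-Bu2AlH at −78 °C would give the chloro aldehyde F2. Intramolecular Nozaki–Hiyama allylation with CrCl2 in THF would then join C3 to C2 through the same bicyclic chair, with the metal in place of the migrating hydrogen, and regenerate the exocyclic C4=C15 alkene. The route is rejoined at 9.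

**Step 1.** Most likely failure: poor control of dienamine geometry and face, because methyl and isopropenyl on the enamine carbon are of similar size, giving low enantiomeric purity; reaction at the γ-terminus of the dienamine could also compete. Fallback: 1 and 2 would be combined under achiral conditions (pyrrolidine, AcOH, then KOH, MeOH) to give the racemic enone F3. Reduction under the conditions of step 2 is reagent-controlled and would convert both enantiomers into (1S)-carbinols, that is 5 and its (1S,4R) diastereomer F4. These would be separated by chromatography, or as the corresponding esters after step 3. Half of the material is lost, but the route is rejoined at 5 without an enantioselective carbon–carbon bond formation.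

**Step 9.** Most likely failure: insufficient discrimination between the equatorial O9 and the axial O8 during silylation, or silyl migration between them, which would send part of the material into elimination toward C10 in step 10. Fallback from 11, avoiding the diol altogether:
- N-bromosuccinimide in aqueous THF would give, by diaxial opening of the α-bromonium ion, the 8α-bromo-9β-hydroxy compound F5.
- K2CO3 in methanol would close it to the 8β,9β-epoxide F6.
- LiNEt2 in ether would isomerise F6 by syn elimination to the 9β-allylic alcohol F7, since the only hydrogen syn to a β-epoxide is the pseudo-axial H-7β.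
- Mitsunobu inversion (4-nitrobenzoic acid, PPh3, DIAD) would give the 9α-(4-nitrobenzoate) F8.
- Methanolysis (K2CO3, MeOH) would rejoin the route at 15.

**Step 12.** Most likely failure: slow axial attack at C7, which is syn-axial to the C5 methyl, allowing halide opening of the epoxide or attack at C8 to compete. Fallback from 16: the slender lithium acetylide–ethylenediamine complex (LiC≡CH·H2NCH2CH2NH2, DMSO, rt) would open the epoxide diaxially to the 7β-ethynyl diol F9. Negishi carboalumination (Me3Al in excess, Cp2ZrCl2, CH2Cl2, then H2O) would add methyl to the internal alkyne carbon and, after protonolysis, give the isopropenyl group, rejoining the route at 18.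

**Step 15.** Most likely failure: erosion of the Z geometry through reversible γ-deprotonation of the activated acid, or acyl transfer to the axial O8. Fallback from 18, which makes the alkene geometry on the substrate: esterification with commercial pent-2-ynoic acid (DCC, DMAP) would give the 9α-pent-2-ynoate F10. Syn addition of Me2CuLi at −78 °C with a cold quench, as in step 13, would then give 22 directly, where the route is rejoined.

## Further compounds

F1 | step 5 | ethyl 2-[(1S,6S)-6-(3-chloroprop-1-en-2-yl)-6-methylcyclohex-2-en-1-yl]acetate | C=C(CCl)[C@@]1(C)CCC=C[C@@H]1CC(=O)OCC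
F2 | step 5 | 2-[(1S,6S)-6-(3-chloroprop-1-en-2-yl)-6-methylcyclohex-2-en-1-yl]acetaldehyde | C=C(CCl)[C@@]1(C)CCC=C[C@@H]1CC=O
F3 | step 1 | racemic 4-methyl-4-(prop-1-en-2-yl)cyclohex-2-en-1-one | C=C(C)C1(C)CCC(=O)C=C1
F4 | step 1 | (1S,4R)-4-methyl-4-(prop-1-en-2-yl)cyclohex-2-en-1-ol | C=C(C)[C@]1(C)CC[C@H](O)C=C1
F5 | step 9 | 8α-bromo-2α-(tert-butyldimethylsilyloxy)-4β,5β-dimethyl-trans-decalin-9β-ol | C1C[C@]2(C)[C@@H](C)C[C@H](O[Si](C)(C)C(C)(C)C)C[C@H]2[C@@H](O)[C@@H]1Br
F6 | step 9 | 8β,9β-epoxy-2α-(tert-butyldimethylsilyloxy)-4β,5β-dimethyl-trans-decalin | C1C[C@]2(C)[C@@H](C)C[C@H](O[Si](C)(C)C(C)(C)C)C[C@H]2[C@H]3O[C@@H]13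
F7 | step 9 | 2α-(tert-butyldimethylsilyloxy)-4β,5β-dimethyl-trans-Δ7-octalin-9β-ol | C1=CC[C@]2(C)[C@@H](C)C[C@H](O[Si](C)(C)C(C)(C)C)C[C@H]2[C@H]1O
F8 | step 9 | 2α-(tert-butyldimethylsilyloxy)-4β,5β-dimethyl-trans-Δ7-octalin-9α-yl 4-nitrobenzoate | C1=CC[C@]2(C)[C@@H](C)C[C@H](O[Si](C)(C)C(C)(C)C)C[C@H]2[C@@H]1OC(=O)c3ccc(cc3)[N+](=O)[O-]
F9 | step 12 | 2α-(tert-butyldimethylsilyloxy)-7β-ethynyl-4β,5β-dimethyl-trans-decalin-8α,9α-diol | C#C[C@H]1C[C@]2(C)[C@@H](C)C[C@H](O[Si](C)(C)C(C)(C)C)C[C@H]2[C@H](O)[C@@H]1O
F10 | step 15 | 2α-(tert-butyldimethylsilyloxy)-8α-hydroxy-4β,5β-dimethyl-7β-(prop-1-en-2-yl)-trans-decalin-9α-yl pent-2-ynoate | C=C(C)[C@H]1C[C@]2(C)[C@@H](C)C[C@H](O[Si](C)(C)C(C)(C)C)C[C@H]2[C@H](OC(=O)C#CCC)[C@@H]1O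
A1 | alternative 1 | trans-octalin with angular C5 formyl, C4 methyl, C2 dioxolane, C8=C9 alkene and 1-(4-methoxybenzyloxy)prop-2-yl on C7 | C[C@@H](COCc3ccc(OC)cc3)[C@H]1C[C@]2(C=O)[C@@H](C)CC4(OCCO4)C[C@H]2C=C1
A2 | alternative 1 | (E,E)-triene with 2-alkylacrolein, C2 dioxolane and 4-methoxybenzyl ether | C=C(C=O)[C@@H](C)CC1(OCCO1)C/C=C/C=C/[C@@H](C)COCc2ccc(OC)cc2
A3 | alternative 2 | ring A cyclohexene with C5 formyl and methyl, C4 methyl, C10 benzyloxymethyl and C2 silyl enol ether | O=C[C@]1(C)[C@@H](C)CC(O[Si](C)(C)C(C)(C)C)=C[C@H]1COCc2ccccc2
A4 | alternative 2 | (E)-5-benzyloxy-2-(tert-butyldimethylsilyloxy)penta-1,3-diene | C=C(O[Si](C)(C)C(C)(C)C)/C=C/COCc1ccccc1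
A5 | alternative 2 | (E)-2-methylbut-2-enal | C/C=C(\C)C=O
A6 | alternative 3 | trans-fused 4β,5β-dimethyl-decalin-9-one 2-ethylene ketal | C1C[C@]2(C)[C@@H](C)CC3(OCCO3)C[C@H]2C(=O)C1
A7 | alternative 3 | cis-fused 4β,5β-dimethyl-8-nor-decalin-9-one 2-ethylene ketal (hydrindanone) | C1C[C@]2(C)[C@@H](C)CC3(OCCO3)C[C@@H]2C1=O
A8 | alternative 3 | (trimethylsilyl)diazomethane | C[Si](C)(C)C=[N+]=[N-]
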